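The earlier runs and the new flask stem from a simulated flask for substances that don't exist, and the scatter is random.

The easy step in elm, the asked flask followed so far, is a mean: its substrate readings lie level from the first one on, so I replace them by their average, 72.0 % of the charge, and ask why the rest stayed.

| flask | substrate | reagent | capture agent | free catalyst | second catalyst | impurity | temperature | remark | time |
|---|---|---|---|---|---|---|---|---|---|
| elm | 0.10 M | 0.25 M | 5 mM | 0.14 mM | 0.50 mM | 0.19 mM | 35 °C | the very flask that is asked about, followed so far |  |
| birch | 0.10 M | 0.38 M | 5 mM | 0.14 mM | 0.50 mM | 0.19 mM | 41 °C | run made earlier |  |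
| flask | 0.10 M | 0.250 M | 5.00 mM | 0.14 mM | 0.50 mM | 0.19 mM | 35 °C |  | 8.0 d |

- elm (time / d: target / %, substrate / %): 0.500: 14.4, 72.4; 0.833: 19.4, 71.7; 1.25: 21.4, 71.7; 2.50: 25.6, 72.2; 4.00: 25.1, 72.4; 6.00: 25.1, 71.6
- birch (time / d: target / %, substrate / %): 0.250: 15.1, 69.9; 0.833: 24.6, 70.3; 1.25: 26.3, 71.1; 2.00: 27.0, 70.6; 3.00: 27.5, 69.9; 4.00: 27.1, 70.6

(readings scatter by 0.5 percentage points)

- what is taken out of target is counted as made
- "the catalyst" is free catalyst with its forms; second catalyst is a second catalyst
- additions bring no volume worth counting

- Friday's: at 8.0 d add reagent, 50.0 % of the amount charged, then wait 2.5 d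
- Thursday's: at 8.0 d take out 90 % of the target then present, then wait 2.5 d
- Monday's: at 8.0 d raise the temperature by 25 K, then wait 2.5 d
- Wednesday's: change nothing and wait 2.5 d more
- Tuesday's: at 8.0 d add free catalyst, 100 % of the amount charged, then wait 2.5 d

* target, in percent of the substrate first charged, at 8.0 d
* which option adds most target ("none" when 2 percentage points or less is all one gets) (Friday's / Thursday's / Monday's / Wednesday's / Tuesday's / none)
* target present, with what was taken out counted in, in percent of the substrate first charged, after Friday's
* target present, with what was taken out counted in, in percent of the substrate first charged, after Tuesday's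

My first guess is that the free catalyst in elm wears out after a set number of turnovers, here 200, so that a second dose buys the same again, a further 28.0 % of the charge. The objection is that elm also holds impurity, 1.36 times the catalyst. If each impurity kills one catalyst, a stoichiometric poison, the fraction of impurity left in elm is 26.3 %.

While catalyst is free, substrate and impurity both fall in proportion to it, so it cancels from the race ratio, a selectivity factor: the logarithm of the substrate fraction left divided by the logarithm of the impurity fraction left, 0.246. Is that an accident of elm? Birch, hotter and richer in reagent, keeps 70.4 % and gives 0.263. But a fixed turnover count would fit birch as well, so the poison remains my bet.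

The bet says that a second dose in elm meets 0.0500 mM of impurity, less than the dose, so 64.3 % of a catalyst charge should outlast it and the substrate should keep falling. Is the wait long enough? Holding the full charge of catalyst through the whole time to elm's first reading gives the slowest rate the readings allow, 0.657 /d. Even that rate, with the surviving catalyst, leaves 25.0 % of the substrate after the wait, and the true race was shorter. Target in elm had reached its level by 2.50 d, the same wait.

That level, 25.3 %, is my answer for now. It is 90.2 % of the substrate lost, so I commit to about that figure after Tuesday's, which is my choice. On this bet the other options find no free catalyst, and Friday's stays at 25.3 %.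

The forecast gives 25.3 %, Tuesday's, 25.6 % after Friday's and 43 % after Tuesday's, holding that “Only fresh catalyst restarts the reaction”. My figure for Tuesday's is higher than the forecast's.

The flask gives 25.1 %, Tuesday's with a gain of 66 percentage points, 25.1 % after Friday's and 91.3 % after Tuesday's.

    open intermediate + capture agent → trapped intermediate (k = 2.30 /M/h, Ea = 59.0 kJ/mol)
    free catalyst + impurity → spent catalyst (k = 73000 /M/h, Ea = 51.0 kJ/mol)
    substrate + free catalyst → free catalyst + open intermediate (k = 18000 /M/h, Ea = 59.0 kJ/mol)
    reagent + second catalyst + open intermediate → second catalyst + target (k = 550 /M²/h, Ea = 38.0 kJ/mol)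
    (constants at 35 °C)

The path from free catalyst and impurity to spent catalyst is the main reason elm stops: the run without it reaches 95.1 % of target against 25.1 %. Elm's table, with 72 % of the substrate and 26 % of the impurity left, gives a race ratio of 0.247. The neighbour charged with 3.5 × 10⁻⁵ M of free catalyst has 81.6 % of its impurity left by the one-for-one count, so the ratio from elm's readings gives 95.1 % of its substrate, and it keeps 95 %.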